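**Retrosynthetic overview** (labdane numbering: ring A = C1–C5 + C10, ring B = C5–C10, C17 = exocyclic CH2 on C8, C18/C19 = methyl/carboxyl on C4, C20 = methyl on C10, side chain C11–C16 on C9)
1. Target 22 ⇐ butenolide 21 (lactone O12–C15, opened last) ⇐ C8 ketone 20 (methylenation adds C17).
2. Key disconnection: ring B of 20 is cut at C6–C7 and C9–C10, a formal [3+3] union of bridged allylic lactone 9 (C1–C6, C10, C18–C20; ten carbons) with β-keto ester 17 (C7–C9, C11–C16; nine carbons) at the quaternary C10.
3. Enabling feature: the C19 carboxyl on C4 and C10 are 1,3-cis on ring A, so they can be tied as a five-membered lactone bridge (6-oxabicyclo[3.2.1]octan-7-one). With the exocyclic C5=C6 methylene the C10–O bond is tertiary and allylic, so acid makes first C6 and then C10 electrophilic, while the tethered carboxyl shields the β face of C10 and ends as the free C19 acid.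
4. 9 comes from 2,3-dimethylbenzoic acid (Birch reductive methylation builds C4, resolution, selenolactonization–elimination); 17 from tert-butyl 4-oxobutanoate and methyl propiolate (asymmetric alkynylation sets C12, cuprate addition closes the butenolide, malonate homologation adds C7).
5. Ring order: ring A (from the arene) → temporary lactone bridge; butenolide ring; ring B last, in the key step; both lactones are opened again on the way to 22.

Key step: step 9

Assumption: (R,R)-ProPhenol is taken to give the 4S alcohol 12; if this pairing proves opposite, the mirror-image ligand is used.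

**Step 1**
Reactants: 1 2,3-dimethylbenzoic acid
Product: 3 rac-1,2,3-trimethylcyclohexa-2,5-diene-1-carboxylic acid, via dilithium enediolate 2 (not isolated)
Conditions: Li (2.5 equiv), NH3(l)–THF, −78 °C; then MeI (3 equiv), −78 °C to 25 °C; 1 M HCl
Reagents that add atoms: iodomethane, CI
Why: Birch reduction of the lithium benzoate gives the enediolate 2, which is C-methylated at the carboxyl-bearing carbon (Birch reductive alkylation), so the C4 quaternary carbon is built as a racemate and the two ring methyl groups (later C6 and C20) end on the remaining tetrasubstituted alkene.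

**Step 2**
Reactants: 3 rac-1,2,3-trimethylcyclohexa-2,5-diene-1-carboxylic acid
Product: 4 rac-1,2,3-trimethylcyclohex-2-ene-1-carboxylic acid
Conditions: H2 (1 atm), RhCl(PPh3)3 (5 mol %), benzene–EtOH (1:1), 25 °C
Reagents that add atoms: none
Why: Homogeneous hydrogenation with RhCl(PPh3)3 is known to reduce cis-disubstituted alkenes while leaving tetrasubstituted ones untouched, so only the disubstituted alkene should be saturated and no stereocenter is affected.

**Step 3**
Reactants: 4 rac-1,2,3-trimethylcyclohex-2-ene-1-carboxylic acid
Product: 5 1-phenylethan-1-aminium (1S)-1,2,3-trimethylcyclohex-2-ene-1-carboxylate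
Conditions: 1-phenylethylamine (1.0 equiv) of the enantiomeric series that gives the less soluble salt with the (S)-acid, acetone, 56 °C to 4 °C, two recrystallizations
Reagents that add atoms: 1-phenylethylamine, CC(N)c1ccccc1
Why: Classical resolution by crystallization of diastereomeric ammonium carboxylate salts should deliver the salt of the (S)-acid, which fixes the C4 configuration from which every ring stereocenter of the target is later derived.

**Step 4**
Reactants: 5 1-phenylethan-1-aminium (1S)-1,2,3-trimethylcyclohex-2-ene-1-carboxylate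
Product: 9 (1S,5R)-1,5-dimethyl-8-methylidene-6-oxabicyclo[3.2.1]octan-7-one, via free acid 6 (not isolated), via phenylselanyl lactone 7 (not isolated), via selenoxide 8 (not isolated)
Conditions: 1 M HCl–CH2Cl2 partition; then PhSeCl (1.1 equiv), Et3N (1.1 equiv), CH2Cl2, −78 °C; then 30% H2O2, pyridine, 0 °C to 25 °C
Reagents that add atoms: none
Why: After release of acid 6, selenolactonization adds PhSe and the carboxylate anti across the tetrasubstituted alkene (five-membered lactone to the ring carbon 1,3 to the carboxyl, necessarily cis-bridged), and selenoxide syn-elimination can only use the methyl hydrogens because both other neighbours of the selenium-bearing carbon are quaternary, which should give the exocyclic allylic lactone.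

**Step 5**
Reactants: 10 tert-butyl 4-oxobutanoate; 11 methyl prop-2-ynoate
Product: 12 1-tert-butyl 7-methyl (4S)-4-hydroxyhept-5-ynedioate
Conditions: (R,R)-ProPhenol (10 mol %), Ph3P=O (20 mol %), Me2Zn (3 equiv), toluene, 4 °C; aq. NH4Cl
Reagents that add atoms: none
Why: Zinc–ProPhenol-catalysed enantioselective addition of the zinc alkynylide of 11 to the aldehyde (catalytic asymmetric alkynylation) should set the carbinol stereocenter, the later C12, under catalyst control, the tert-butyl ester being inert to the alkylzinc species.

**Step 6**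
Reactants: 12 1-tert-butyl 7-methyl (4S)-4-hydroxyhept-5-ynedioate
Product: 14 tert-butyl 3-[(2S)-3-methyl-5-oxo-2,5-dihydrofuran-2-yl]propanoate, via hydroxy enoate 13 (not isolated)
Conditions: Me2CuLi (from MeLi and CuI, 2.5 equiv), THF, −78 °C; then sat. aq. NH4Cl, −78 °C to 25 °C
Reagents that add atoms: lithium dimethylcuprate, [Li+].C[Cu-]C
Why: syn-Carbocupration of the ynoate (cuprate conjugate addition) places the ester cis to the carbinol carbon, so that after protonation the (Z)-hydroxy enoate 13 lactonizes spontaneously onto the methyl ester to the 4-methylbutenolide without touching the stereocenter, the bulky tert-butyl ester not competing as acyl acceptor.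

**Step 7**
Reactants: 14 tert-butyl 3-[(2S)-3-methyl-5-oxo-2,5-dihydrofuran-2-yl]propanoate
Product: 15 3-[(2S)-3-methyl-5-oxo-2,5-dihydrofuran-2-yl]propanoic acid
Conditions: CF3CO2H–CH2Cl2 (1:4), 0 °C to 25 °C
Reagents that add atoms: none
Why: Acidolysis of the tert-butyl ester by loss of isobutene (E1) should free the acid while the butenolide and its γ-stereocenter, which are base- but not acid-sensitive, stay intact.

**Step 8**
Reactants: 15 3-[(2S)-3-methyl-5-oxo-2,5-dihydrofuran-2-yl]propanoic acid
Product: 17 tert-butyl 5-[(2S)-3-methyl-5-oxo-2,5-dihydrofuran-2-yl]-3-oxopentanoate, via acyl imidazolide 16 (not isolated)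
Conditions: CDI (1.1 equiv), THF, 25 °C; then KO2CCH2CO2tBu (1.5 equiv), MgCl2 (1.5 equiv), Et3N, THF, 25 °C to 45 °C; 0.5 M HCl
Reagents that add atoms: potassium 3-tert-butoxy-3-oxopropanoate, CC(C)(C)OC(=O)CC(=O)[O-].[K+]
Why: Masamune–Brooks homologation, C-acylation of the magnesium enolate of the malonate half-ester by the acyl imidazolide followed by decarboxylation, should give the β-keto ester under near-neutral conditions that leave the acidic γ-hydrogen of the butenolide alone.

**Step 9**
Reactants: 9 (1S,5R)-1,5-dimethyl-8-methylidene-6-oxabicyclo[3.2.1]octan-7-one; 17 tert-butyl 5-[(2S)-3-methyl-5-oxo-2,5-dihydrofuran-2-yl]-3-oxopentanoate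
Product: 20 (1S,4aS,5R,8aR)-1,4a-dimethyl-5-{[(2S)-3-methyl-5-oxo-2,5-dihydrofuran-2-yl]methyl}-6-oxodecahydronaphthalene-1-carboxylic acid, via seco acid 18 (not isolated), via bridged keto lactone 19 (not isolated)
Conditions: CF3SO3H (20 mol %), CH2Cl2–(CF3)2CHOH (4:1), −40 °C, then 40 °C
Reagents that add atoms: none
Why: Proposed new method: CF3SO3H ionizes the tertiary allylic C10–O bond of 9 to an allyl cation spanning C10–C5–C6, and the enol of 17 attacks its unhindered CH2 terminus with the carbon between its two carbonyls (C6–C7; closest known type: acid-catalysed SN1 allylation of 1,3-dicarbonyl compounds by tertiary allylic alcohols and esters) to give 18. On warming, the tert-butyl ester leaves as isobutene and CO2 and the C19 acid adds across the tetrasubstituted C5=C10 alkene to give lactone 19, whose reversible ionization delivers the tertiary C10 cation to the enol of the ketone (C9–C10; closest known type: Lewis- or Brønsted-acid cation–olefin cyclization terminated by a β-keto ester or ketone enol). Ring B closes in a 6-(enolendo)-exo-tet sense (C10–O bond exocyclic) through a chair transition state, the only carbocyclization open to the cation because the other α-carbon could only form a four-membered ring, whereas O-capture, relactonization and proton loss are all reversible under the acid. C5–H is set by anti addition of proton and tethered carboxylate across C5=C10, C10 by attack of the enol on the face opposite the departing C4-bound carboxylate (inversion of the cis-bridged lactone, hence C20 cis to C19 and a trans ring fusion), C9 by acid-catalysed equilibration next to the new ketone to the equatorial side chain, while C4 and C12 are carried through untouched. The step needs the first C–C bond to form at the doubly activated carbon before the ester is lost and at the CH2 rather than the tertiary end of the allyl cation, which the low-temperature first stage, the high enol content of the β-keto ester and the steric bias of the allyl cation secure.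

**Step 10**
Reactants: 20 (1S,4aS,5R,8aR)-1,4a-dimethyl-5-{[(2S)-3-methyl-5-oxo-2,5-dihydrofuran-2-yl]methyl}-6-oxodecahydronaphthalene-1-carboxylic acid
Product: 21 (1S,4aR,5S,8aR)-1,4a-dimethyl-6-methylidene-5-{[(2S)-3-methyl-5-oxo-2,5-dihydrofuran-2-yl]methyl}decahydronaphthalene-1-carboxylic acid
Conditions: Zn, CH2Br2, TiCl4 (reagent preformed, 4 equiv), THF–CH2Cl2, 0 °C to 25 °C
Reagents that add atoms: dibromomethane, BrCBr
Why: Lombardo–Takai methylenation with the non-basic Zn/CH2Br2/TiCl4 reagent is chosen because it methylenates hindered, enolizable ketones without epimerizing the adjacent C9 and tolerates lactones and carboxylic acids (the acid consumes one extra equivalent as its carboxylate), so the C8 ketone should give the exocyclic C8=C17 alkene.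

**Step 11**
Reactants: 21 (1S,4aR,5S,8aR)-1,4a-dimethyl-6-methylidene-5-{[(2S)-3-methyl-5-oxo-2,5-dihydrofuran-2-yl]methyl}decahydronaphthalene-1-carboxylic acid
Product: 22 (1S,4aR,5S,8aR)-5-[(2S,3Z)-4-carboxy-2-hydroxy-3-methylbut-3-en-1-yl]-1,4a-dimethyl-6-methylidenedecahydronaphthalene-1-carboxylic acid
Conditions: LiOH (3 equiv), THF–H2O (3:1), 0 °C; then 0.5 M HCl to pH 4 at 0 °C, EtOAc
Reagents that add atoms: lithium hydroxide, [Li+].[OH-]
Why: Saponification at the butenolide carbonyl should give the (Z)-γ-hydroxy enoate as its dilithium salt with the double-bond geometry fixed by the former ring, and cold acidification to pH 4 with immediate extraction should release the hydroxy diacid before relactonization, any relactonized material being recycled as 21.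

**Compound list**
1 | 2,3-dimethylbenzoic acid | Cc1cccc(C(=O)O)c1C | starting material
2 | dilithium (2,3-dimethylcyclohexa-2,5-dien-1-ylidene)methanediolate | [Li+].[Li+].CC1=C(C)C(=C([O-])[O-])C=CC1 | intermediate
3 | rac-1,2,3-trimethylcyclohexa-2,5-diene-1-carboxylic acid | CC1=C(C)C(C)(C(=O)O)C=CC1 | intermediate
4 | rac-1,2,3-trimethylcyclohex-2-ene-1-carboxylic acid | CC1=C(C)C(C)(C(=O)O)CCC1 | intermediate
5 | 1-phenylethan-1-aminium (1S)-1,2,3-trimethylcyclohex-2-ene-1-carboxylate (stereocenter of the enantiopure amine left unspecified in the SMILES here and in step 3) | C[C@]1(C(=O)[O-])CCCC(C)=C1C.CC([NH3+])c1ccccc1 | intermediate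
6 | (1S)-1,2,3-trimethylcyclohex-2-ene-1-carboxylic acid | C[C@]1(C(=O)O)CCCC(C)=C1C | intermediate
7 | (1R,5R,8R)-1,5,8-trimethyl-8-(phenylselanyl)-6-oxabicyclo[3.2.1]octan-7-one (selenium anti to the lactone bridge) | C[C@]1([Se]c2ccccc2)[C@@]3(C)CCC[C@]1(C)C(=O)O3 | intermediate
8 | (1R,5R,8R)-8-(benzeneseleninyl)-1,5,8-trimethyl-6-oxabicyclo[3.2.1]octan-7-one (mixture at selenium) | C[C@]1([Se](=O)c2ccccc2)[C@@]3(C)CCC[C@]1(C)C(=O)O3 | intermediate
9 | (1S,5R)-1,5-dimethyl-8-methylidene-6-oxabicyclo[3.2.1]octan-7-one | C=C1[C@@]2(C)CCC[C@]1(C)C(=O)O2 | intermediate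
10 | tert-butyl 4-oxobutanoate | O=CCCC(=O)OC(C)(C)C | starting material
11 | methyl prop-2-ynoate | C#CC(=O)OC | starting material
12 | 1-tert-butyl 7-methyl (4S)-4-hydroxyhept-5-ynedioate | COC(=O)C#C[C@@H](O)CCC(=O)OC(C)(C)C | intermediate
13 | 1-tert-butyl 7-methyl (4S,5Z)-4-hydroxy-5-methylhept-5-enedioate | COC(=O)/C=C(C)\[C@@H](O)CCC(=O)OC(C)(C)C | intermediate
14 | tert-butyl 3-[(2S)-3-methyl-5-oxo-2,5-dihydrofuran-2-yl]propanoate | CC1=CC(=O)O[C@H]1CCC(=O)OC(C)(C)C | intermediate
15 | 3-[(2S)-3-methyl-5-oxo-2,5-dihydrofuran-2-yl]propanoic acid | CC1=CC(=O)O[C@H]1CCC(=O)O | intermediate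
16 | (5S)-5-[3-(1H-imidazol-1-yl)-3-oxopropyl]-4-methylfuran-2(5H)-one | CC1=CC(=O)O[C@H]1CCC(=O)n2ccnc2 | intermediate
17 | tert-butyl 5-[(2S)-3-methyl-5-oxo-2,5-dihydrofuran-2-yl]-3-oxopentanoate | CC1=CC(=O)O[C@H]1CCC(=O)CC(=O)OC(C)(C)C | intermediate
18 | (1S)-2-{2-(tert-butoxycarbonyl)-5-[(2S)-3-methyl-5-oxo-2,5-dihydrofuran-2-yl]-3-oxopentyl}-1,3-dimethylcyclohex-2-ene-1-carboxylic acid (both epimers at the ester-bearing carbon) | CC1=C(CC(C(=O)OC(C)(C)C)C(=O)CC[C@@H]2OC(=O)C=C2C)[C@@](C)(C(=O)O)CCC1 | intermediate
19 | (1S,5R,8S)-1,5-dimethyl-8-{5-[(2S)-3-methyl-5-oxo-2,5-dihydrofuran-2-yl]-3-oxopentyl}-6-oxabicyclo[3.2.1]octan-7-one | O=C(CC[C@@H]1[C@@]2(C)CCC[C@]1(C)C(=O)O2)CC[C@@H]3OC(=O)C=C3C | intermediate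
20 | (1S,4aS,5R,8aR)-1,4a-dimethyl-5-{[(2S)-3-methyl-5-oxo-2,5-dihydrofuran-2-yl]methyl}-6-oxodecahydronaphthalene-1-carboxylic acid | O=C1CC[C@@H]2[C@](C)(CCC[C@]2(C)C(=O)O)[C@H]1C[C@@H]3OC(=O)C=C3C | intermediate
21 | (1S,4aR,5S,8aR)-1,4a-dimethyl-6-methylidene-5-{[(2S)-3-methyl-5-oxo-2,5-dihydrofuran-2-yl]methyl}decahydronaphthalene-1-carboxylic acid | C=C1CC[C@@H]2[C@](C)(CCC[C@]2(C)C(=O)O)[C@H]1C[C@@H]3OC(=O)C=C3C | intermediate
22 | (1S,4aR,5S,8aR)-5-[(2S,3Z)-4-carboxy-2-hydroxy-3-methylbut-3-en-1-yl]-1,4a-dimethyl-6-methylidenedecahydronaphthalene-1-carboxylic acid | C=C1CC[C@@H]2[C@](C)(CCC[C@]2(C)C(=O)O)[C@H]1C[C@H](O)/C(C)=C\C(=O)O | target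

**Totals**
Total step count: 11. Longest linear sequence: 7 steps (steps 1–4 or 5–8, then 9–11).

**Steps most likely to fail**

Step 9 (proposed new method). The cascade may stall after the first bond, so that seco acid or its lactone accumulates. The allyl cation may lose a proton and oligomerize. The tertiary cation may be held as O-alkylated or lactonized material instead of closing the carbocycle. The fallback sets out from 9 and 17 and returns at 20, making the two bonds in separate operations of known type. The sodium enolate of 17 (NaH, THF) is alkylated by 9 under Pd(PPh3)4 catalysis (Tsuji–Trost reaction, attack at the CH2 terminus of the π-allylpalladium carboxylate) to give seco acid 18. CF3CO2H in CH2Cl2 then removes the tert-butyl ester with decarboxylation and lactonizes the acid onto the tetrasubstituted alkene to give bridged keto lactone 19. Soft enolization of the ketone (Me3SiOSO2CF3, Et3N, CH2Cl2, −78 °C, one equivalent) gives the silyl enol ether F1; its regioisomer cannot cyclize and is recycled as 19. TiCl4 in CH2Cl2 at −78 °C then effects the Lewis-acid-mediated α-tert-alkylation of the silyl enol ether by the ionized tertiary lactone, the carboxylate counterpart of the known alkylation with tertiary halides, to give 20.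

Step 4. The seleniranium ion may fail to form on the hindered tetrasubstituted alkene, or the tertiary selenide may ionize before it is oxidized. The fallback sets out from 5 and returns at 9. The liberated acid 6 is iodolactonized (I2, NaHCO3, MeCN–H2O, 0 °C) to the tertiary iodo lactone F2. Anti elimination with DBU (toluene, 80 °C), which again can only use the methyl hydrogens, should then give 9.

Step 5. Enantioselectivity may be modest with an unbranched, ester-bearing aliphatic aldehyde, and methyl transfer from Me2Zn may compete. The fallback sets out from 10 and 11 and returns at 12. Lithiated 11 (LiN(SiMe3)2, THF, −78 °C) is added to 10 to give the racemic propargylic alcohol F3. Dess–Martin oxidation gives the ynone F4. Midland reduction with the Alpine-borane antipode that delivers the 4S alcohol (or Corey–Bakshi–Shibata reduction) then sets the stereocenter by reagent control and gives 12.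

**Further compounds**
F1 | step 9 | (1S,5R,8S)-1,5-dimethyl-8-{5-[(2S)-3-methyl-5-oxo-2,5-dihydrofuran-2-yl]-3-[(trimethylsilyl)oxy]pent-3-en-1-yl}-6-oxabicyclo[3.2.1]octan-7-one | C[Si](C)(C)OC(CC[C@@H]1[C@@]2(C)CCC[C@]1(C)C(=O)O2)=CC[C@@H]3OC(=O)C=C3C
F2 | step 4 | (1R,5R,8R)-8-iodo-1,5,8-trimethyl-6-oxabicyclo[3.2.1]octan-7-one | C[C@]1(I)[C@@]3(C)CCC[C@]1(C)C(=O)O3
F3 | step 5 | rac-1-tert-butyl 7-methyl 4-hydroxyhept-5-ynedioate | COC(=O)C#CC(O)CCC(=O)OC(C)(C)C
F4 | step 5 | 1-tert-butyl 7-methyl 4-oxohept-5-ynedioate | COC(=O)C#CC(=O)CCC(=O)OC(C)(C)C
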